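The ring is numbered C1 (epoxide CH), C2, C3, C4 (alkene carbon bearing ester carbon C15), C5 (alkene CH), C6, C7 (CH bearing isopropenyl C11(=C13H2)CH3), C8, C9 (CHOAc), C10 (epoxide carbon bearing C14H2O-isobutyrate); C6′ is a carboxyl carbon on C6 that leaves as CO2.
Because C4=C5–C6–C7–C11=C13 is a 1,5-diene and C6 is the γ-carbon of the C15 enoate, the first cut is C6–C7: with C6′ restored on C6 and tied to O–C13, the ten-membered ring becomes the 14-membered allyl glutaconate lactone 21.
Further cuts: lactone C6′–O, C7=C11 (cross-metathesis), C3–C4 (glutaconate alkylation), C8–C9 (allylation), the epoxide C–O bonds and C1–C10 (Baylis–Hillman).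
Forward, the chain grows linearly (C1–C10, C9–C8, C3–C4, C7=C11); the 14-membered lactone closes in step 16 and is contracted to the carbocycle in the last step.
Stereochemistry: C1/C10 from Sharpless epoxidation (D-(−)-tartrate) of an alkene whose geometry comes from the Baylis–Hillman bromide; C9 from reagent-controlled allylboration; C7 from the [3,3] shift across the (E)-C7=C11 alkene; the C4=C5 geometry is thermodynamic.

Key step: step 18

Remark: in 15–21 the glutaconate unit is drawn as the conjugated (E)-2-alkyl form; minor positional or geometric isomers should not need separation, since all give the same anion and silyl ketene acetal in step 18. Aldehyde 1 and the allylborane of step 7 are taken as catalogue items.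

Step 1
Reactants: 1 3-(tert-butyldimethylsilyloxy)propanal; 2 methyl acrylate
Product: 3 methyl 5-(tert-butyldimethylsilyloxy)-3-hydroxy-2-methylidenepentanoate (racemic)
Conditions: DABCO (0.5 equiv), 2 (excess), neat, rt
Reagents that add atoms: none
Why: Morita–Baylis–Hillman reaction joins the acrylate α-carbon (C10) to the aldehyde carbon (C1); the racemic carbinol centre is erased in step 2.

Step 2
Reactants: 3 Baylis–Hillman alcohol
Product: 4 methyl (2Z)-2-(bromomethyl)-5-(tert-butyldimethylsilyloxy)pent-2-enoate
Conditions: NBS, Me2S, CH2Cl2, 0 °C to rt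
Reagents that add atoms: N-bromosuccinimide, O=C1CCC(=O)N1Br
Why: Activation of the alcohol as an alkoxysulfonium salt and SN2′ return of bromide (the known allylic transposition of Baylis–Hillman alcohols) should give the conjugated bromide with the chain trans to the ester, which is the C2-trans-to-C9 geometry the epoxide needs.

Step 3
Reactants: 4 allylic bromide
Product: 5 methyl (2E)-2-[(4-methoxyphenoxy)methyl]-5-(tert-butyldimethylsilyloxy)pent-2-enoate
Conditions: 4-methoxyphenol, K2CO3, acetone, rt
Reagents that add atoms: 4-methoxyphenol, COc1ccc(O)cc1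
Why: Williamson etherification (SN2) at the primary allylic bromide keeps the alkene geometry and masks O14 as an aryl ether that survives hydride, titanium and boron reagents.

Step 4
Reactants: 5 aryl ether ester
Product: 6 (2Z)-2-[(4-methoxyphenoxy)methyl]-5-(tert-butyldimethylsilyloxy)pent-2-en-1-ol (hydroxymethyl trans to the chain)
Conditions: DIBAL-H, CH2Cl2, −78 °C; Rochelle salt work-up
Reagents that add atoms: none
Why: DIBAL-H 1,2-reduction of the enoate should give the allylic alcohol (C9) without touching the ethers.

Step 5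
Reactants: 6 allylic alcohol
Product: 7 epoxy alcohol {(2S,3R)-3-[2-(tert-butyldimethylsilyloxy)ethyl]-2-[(4-methoxyphenoxy)methyl]oxiran-2-yl}methanol
Conditions: Ti(Oi-Pr)4 (10 mol %), D-(−)-diethyl tartrate (12 mol %), t-BuOOH, 4 Å MS, CH2Cl2, −20 °C
Reagents that add atoms: tert-butyl hydroperoxide, CC(C)(C)OO
Why: Sharpless asymmetric epoxidation directed by the C9 hydroxyl, which is (E)-disposed to the chain (a good substrate class); D-(−)-tartrate should deliver oxygen to the face that gives C1 (R) and the required C10 configuration.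

Step 6
Reactants: 7 epoxy alcohol
Product: 8 epoxy aldehyde (2S,3R)-3-[2-(tert-butyldimethylsilyloxy)ethyl]-2-[(4-methoxyphenoxy)methyl]oxirane-2-carbaldehyde
Conditions: PhI(OAc)2, TEMPO (cat.), CH2Cl2, rt
Reagents that add atoms: none
Why: TEMPO/iodine(III) oxidation of a primary alcohol stops at the aldehyde, and the α-quaternary epoxy aldehyde cannot epimerise.

Step 7
Reactants: 8 epoxy aldehyde
Product: 9 homoallylic alcohol (1S)-1-{(2R,3R)-3-[2-(tert-butyldimethylsilyloxy)ethyl]-2-[(4-methoxyphenoxy)methyl]oxiran-2-yl}but-3-en-1-ol (C9 S)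
Conditions: (−)-Ipc2B(allyl), Et2O, −78 °C; then ethanolamine, rt
Reagents that add atoms: (−)-B-allyldiisopinocampheylborane, C=CCB([C@@H]1C[C@@H]2C[C@@H](C2(C)C)[C@H]1C)[C@@H]1C[C@@H]2C[C@@H](C2(C)C)[C@H]1C
Why: Brown allylation through a chair six-membered transition state; the isopinocampheyl groups of the (+)-α-pinene-derived reagent direct allyl to the Si face of the aldehyde and so set C9 (S) under reagent control, and the non-basic work-up avoids Payne rearrangement.

Step 8
Reactants: 9 homoallylic alcohol
Product: 10 diol (1S)-1-{(2R,3R)-3-[2-(tert-butyldimethylsilyloxy)ethyl]-2-(hydroxymethyl)oxiran-2-yl}but-3-en-1-ol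
Conditions: CAN, pyridine, MeCN/H2O (4:1), 0 °C
Reagents that add atoms: none
Why: Oxidative cleavage of the p-methoxyphenyl ether (arene radical cation, then hydrolysis to benzoquinone) is placed here, before any oxidisable enolisable diester is present; buffering should spare the epoxide and the silyl ether.

Step 9
Reactants: 10 diol
Product: 11 {(2R,3R)-3-[2-(tert-butyldimethylsilyloxy)ethyl]-2-[(1S)-1-hydroxybut-3-en-1-yl]oxiran-2-yl}methyl 2-methylpropanoate
Conditions: i-PrCOCl, 2,4,6-collidine, CH2Cl2, −40 °C
Reagents that add atoms: isobutyryl chloride, CC(C)C(=O)Cl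
Why: Acylation at low temperature should select the primary C14 hydroxyl over the hindered secondary C9 hydroxyl, and the primary ester is the thermodynamically preferred site, so acyl migration is not a concern.

Step 10
Reactants: 11 silyl ether
Product: 12 {(2R,3R)-2-[(1S)-1-hydroxybut-3-en-1-yl]-3-(2-hydroxyethyl)oxiran-2-yl}methyl 2-methylpropanoate
Conditions: TBAF, AcOH, THF, 0 °C to rt
Reagents that add atoms: none
Why: Fluoride desilylation buffered with acetic acid should free the C3 hydroxyl without Payne rearrangement or ester cleavage.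

Step 11
Reactants: 12 diol
Product: 13 {(2R,3R)-2-[(1S)-1-hydroxybut-3-en-1-yl]-3-(2-iodoethyl)oxiran-2-yl}methyl 2-methylpropanoate
Conditions: PPh3, I2, imidazole, THF, 0 °C
Reagents that add atoms: iodine, II
Why: Appel iodination: the unhindered primary alkoxyphosphonium ion is displaced by iodide (SN2), the secondary C9 hydroxyl next to a quaternary carbon is not substituted, and imidazole keeps the medium non-acidic for the epoxide.

Step 12
Reactants: 13 iodide; 14 dimethyl glutaconate
Product: 15 dimethyl (2E)-2-{2-[(2R,3R)-3-[(1S)-1-hydroxybut-3-en-1-yl]-3-(isobutyryloxymethyl)oxiran-2-yl]ethyl}pent-2-enedioate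
Conditions: NaH, 14 (excess), DMF, 0 °C to rt
Reagents that add atoms: none
Why: SN2 C-alkylation of the sodium salt of a vinylogous malonate forms C3–C4; excess nucleophile curbs dialkylation and lets the first-formed 4-alkyl isomer settle by proton exchange as the conjugated 2-alkyl diester, and the weakly basic anion leaves hydroxyl, isobutyrate and epoxide alone.

Step 13
Reactants: 15 dimethyl 2-alkylglutaconate
Product: 16 (3E)-4-(methoxycarbonyl)-6-[(2R,3R)-3-[(1S)-1-hydroxybut-3-en-1-yl]-3-(isobutyryloxymethyl)oxiran-2-yl]hex-3-enoic acid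
Conditions: Me3SnOH, ClCH2CH2Cl, 70 °C; cold 0.1 M HCl wash
Reagents that add atoms: trimethyltin hydroxide, C[Sn](C)(C)O
Why: Ester hydrolysis with trimethyltin hydroxide is governed by steric access, so the unhindered CH2CO2Me group (C6′) should react ahead of the conjugated α-branched C15 ester and the branched, neopentyl-type isobutyrate; the neutral medium avoids Payne rearrangement.

Step 14
Reactants: 16 acid; 17 methacrolein
Product: 18 enal acid (16 with the terminal vinyl group replaced by (E)-CH=C(CH3)CHO)
Conditions: Hoveyda–Grubbs II (5 mol %), 17 (excess), CH2Cl2, 40 °C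
Reagents that add atoms: none
Why: Olefin cross-metathesis of a terminal alkene with methacrolein gives the thermodynamic (E)-2-methyl enal, which fixes the C7=C11 geometry; the electron-poor trisubstituted glutaconate alkene is inert and the free acid and alcohol are tolerated.

Step 15
Reactants: 18 enal acid
Product: 19 hydroxy acid (18 with CHO reduced to the C13 allylic CH2OH)
Conditions: NaBH4, CeCl3·7H2O, MeOH, −40 °C
Reagents that add atoms: none
Why: Luche reduction is a 1,2-reduction selective for the aldehyde, so the three esters, the acid and the epoxide should remain.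

Step 16
Reactants: 19 hydroxy acid
Product: 20 14-membered lactone with free C9 hydroxyl (C6′(=O)–O–C13)
Conditions: MNBA, DMAP, CH2Cl2 (1 mM, slow addition), rt
Reagents that add atoms: none
Why: Shiina macrolactonisation through the mixed anhydride; the primary allylic C13 hydroxyl closes an unstrained 14-membered ring far faster than the hindered secondary C9 hydroxyl could close a ten-membered one.

Step 17
Reactants: 20 hydroxy lactone
Product: 21 14-membered allyl glutaconate lactone carrying epoxide, C9 acetate and C14 isobutyrate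
Conditions: Ac2O, pyridine, DMAP (cat.), CH2Cl2, 0 °C to rt
Reagents that add atoms: acetic anhydride, CC(=O)OC(C)=O
Why: DMAP-catalysed acetylation of the hindered secondary alcohol completes the ester pattern of the target under conditions too weakly basic to harm the lactone.

Step 18
Reactants: 21 glutaconate lactone
Product: 25 CNP0372928.1 (target), via silyl ketene acetal 22 (not isolated), via ten-ring silyl ester 23 (not isolated), via deconjugated ester 24 (not isolated)
Conditions: BSA (0.3 equiv), KOAc (0.1 equiv), PhMe, 110 °C; then DBU (0.2 equiv), rt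
Reagents that add atoms: none
Why: Proposed new method: C6 of 21 lies between the lactone carbonyl and the C4=C5–CO2Me unit, so catalytic silyl transfer (BSA/KOAc) should give the conjugated silyl ketene acetal 22, in which C6=C(OSi)–O–C13–C11=C7 is a 1,5-diene; the [3,3] shift forms C6–C7, cleaves O–C13 and turns C11=C13 into the isopropenyl group, acetate then frees the carboxylate of 23, CO2 is lost from this vinylogous malonate and the ester dienolate is protonated to 24, which DBU moves into conjugation. The closest known reaction types are the decarboxylative Claisen rearrangement of allyl esters of sulfonyl- or carbonyl-activated acetic acids under the same silylating conditions and the Ireland–Claisen ring contraction of macrolactones; new here is that the second activating group acts through a C=C bond and that both events are run inside one ring. The ten-membered ring arises by transannular ring contraction (14 to 10 atoms), the six-centre array lying within the lactone and taking the boat- or chair-like shape the eight-atom tether permits. C7, the only new stereocentre, is set by the face of the (E)-C7=C11 alkene that C6 reaches, a choice made by the alkene geometry and the neighbouring C9 acetoxy/epoxide segment, which is expected to stay outside the pericyclic array and give the cis C7/C9 relation (7S); this is the least secure point of the step. The step needs the [3,3] shift to outrun C-silylation and attack of the stabilised anion on the epoxide or acyloxy groups, which the near-neutral conditions, the low basicity of the glutaconate anion and the proximity of the termini in the ring should secure, and the final C4=C5 geometry is the thermodynamic one (ester trans to C6).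

Compound list
1 | 3-(tert-butyldimethylsilyloxy)propanal | CC(C)(C)[Si](C)(C)OCCC=O | starting material
2 | methyl acrylate | C=CC(=O)OC | starting material
3 | methyl 5-(tert-butyldimethylsilyloxy)-3-hydroxy-2-methylidenepentanoate (racemic) | C=C(C(=O)OC)C(O)CCO[Si](C)(C)C(C)(C)C | intermediate
4 | methyl (2Z)-2-(bromomethyl)-5-(tert-butyldimethylsilyloxy)pent-2-enoate | COC(=O)/C(CBr)=C/CCO[Si](C)(C)C(C)(C)C | intermediate
5 | methyl (2E)-2-[(4-methoxyphenoxy)methyl]-5-(tert-butyldimethylsilyloxy)pent-2-enoate | COC(=O)/C(COc1ccc(OC)cc1)=C/CCO[Si](C)(C)C(C)(C)C | intermediate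
6 | (2Z)-2-[(4-methoxyphenoxy)methyl]-5-(tert-butyldimethylsilyloxy)pent-2-en-1-ol | OC/C(COc1ccc(OC)cc1)=C/CCO[Si](C)(C)C(C)(C)C | intermediate
7 | {(2S,3R)-3-[2-(tert-butyldimethylsilyloxy)ethyl]-2-[(4-methoxyphenoxy)methyl]oxiran-2-yl}methanol | CC(C)(C)[Si](C)(C)OCC[C@H]1O[C@]1(COc2ccc(OC)cc2)CO | intermediate
8 | (2S,3R)-3-[2-(tert-butyldimethylsilyloxy)ethyl]-2-[(4-methoxyphenoxy)methyl]oxirane-2-carbaldehyde | CC(C)(C)[Si](C)(C)OCC[C@H]1O[C@]1(COc2ccc(OC)cc2)C=O | intermediate
9 | (1S)-1-{(2R,3R)-3-[2-(tert-butyldimethylsilyloxy)ethyl]-2-[(4-methoxyphenoxy)methyl]oxiran-2-yl}but-3-en-1-ol | CC(C)(C)[Si](C)(C)OCC[C@H]1O[C@]1(COc2ccc(OC)cc2)[C@@H](O)CC=C | intermediate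
10 | (1S)-1-{(2R,3R)-3-[2-(tert-butyldimethylsilyloxy)ethyl]-2-(hydroxymethyl)oxiran-2-yl}but-3-en-1-ol | CC(C)(C)[Si](C)(C)OCC[C@H]1O[C@]1(CO)[C@@H](O)CC=C | intermediate
11 | {(2R,3R)-3-[2-(tert-butyldimethylsilyloxy)ethyl]-2-[(1S)-1-hydroxybut-3-en-1-yl]oxiran-2-yl}methyl 2-methylpropanoate | CC(C)(C)[Si](C)(C)OCC[C@H]1O[C@]1(COC(=O)C(C)C)[C@@H](O)CC=C | intermediate
12 | {(2R,3R)-2-[(1S)-1-hydroxybut-3-en-1-yl]-3-(2-hydroxyethyl)oxiran-2-yl}methyl 2-methylpropanoate | OCC[C@H]1O[C@]1(COC(=O)C(C)C)[C@@H](O)CC=C | intermediate
13 | {(2R,3R)-2-[(1S)-1-hydroxybut-3-en-1-yl]-3-(2-iodoethyl)oxiran-2-yl}methyl 2-methylpropanoate | ICC[C@H]1O[C@]1(COC(=O)C(C)C)[C@@H](O)CC=C | intermediate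
14 | dimethyl glutaconate, dimethyl (2E)-pent-2-enedioate | COC(=O)/C=C/CC(=O)OC | starting material
15 | dimethyl (2E)-2-{2-[(2R,3R)-3-[(1S)-1-hydroxybut-3-en-1-yl]-3-(isobutyryloxymethyl)oxiran-2-yl]ethyl}pent-2-enedioate | COC(=O)C/C=C(/C(=O)OC)CC[C@H]1O[C@]1(COC(=O)C(C)C)[C@@H](O)CC=C | intermediate
16 | (3E)-4-(methoxycarbonyl)-6-[(2R,3R)-3-[(1S)-1-hydroxybut-3-en-1-yl]-3-(isobutyryloxymethyl)oxiran-2-yl]hex-3-enoic acid | OC(=O)C/C=C(/C(=O)OC)CC[C@H]1O[C@]1(COC(=O)C(C)C)[C@@H](O)CC=C | intermediate
17 | methacrolein | C=C(C)C=O | starting material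
18 | enal acid: 16 with the vinyl group replaced by (E)-CH=C(CH3)CHO | OC(=O)C/C=C(/C(=O)OC)CC[C@H]1O[C@]1(COC(=O)C(C)C)[C@@H](O)C/C=C(\C)C=O | intermediate
19 | hydroxy acid (seco acid): 18 with CHO reduced to the C13 allylic alcohol | OC(=O)C/C=C(/C(=O)OC)CC[C@H]1O[C@]1(COC(=O)C(C)C)[C@@H](O)C/C=C(\C)CO | intermediate
20 | 14-membered glutaconate lactone with free C9 hydroxyl, (E)-C4=C5 and (E)-C7=C11 | O=C1C/C=C(/C(=O)OC)CC[C@H]2O[C@]2(COC(=O)C(C)C)[C@@H](O)C/C=C(\C)CO1 | intermediate
21 | 14-membered glutaconate lactone with C9 acetate and C14 isobutyrate | O=C1C/C=C(/C(=O)OC)CC[C@H]2O[C@]2(COC(=O)C(C)C)[C@@H](OC(C)=O)C/C=C(\C)CO1 | intermediate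
22 | trimethylsilyl ketene acetal of 21 at the lactone carbonyl (C6=C6′(OSiMe3)–O) | C[Si](C)(C)OC1=C/C=C(/C(=O)OC)CC[C@H]2O[C@]2(COC(=O)C(C)C)[C@@H](OC(C)=O)C/C=C(\C)CO1 | intermediate
23 | ring-contracted ten-membered trimethylsilyl ester (C6–CO2SiMe3, C6 epimers) | C=C(C)[C@H]1C(C(=O)O[Si](C)(C)C)/C=C(/C(=O)OC)CC[C@H]2O[C@]2(COC(=O)C(C)C)[C@@H](OC(C)=O)C1 | intermediate
24 | deconjugated ester (C5=C6 alkene, C4–H; C4 and alkene geometry undefined) | C=C(C)[C@H]1C=CC(C(=O)OC)CC[C@H]2O[C@]2(COC(=O)C(C)C)[C@@H](OC(C)=O)C1 | intermediate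
25 | CNP0372928.1 | C=C(C)[C@H]1C/C=C(/C(=O)OC)CC[C@H]2O[C@]2(COC(=O)C(C)C)[C@@H](OC(C)=O)C1 | target

Total step count: 18. Longest linear sequence: 18 steps (1 to 25); 2, 14 and 17 are purchased.

Steps most likely to fail

Step 18. The catalytic silyl-transfer cycle may stall: the stabilised anion may be silylated on carbon or attack the epoxide instead of rearranging, or the silyl ester may not lose CO2. The face of C7 is also not secured by precedent. The fallback separates the events and uses stoichiometric, known reactions. Starting from 21, classical Ireland–Claisen conditions (LiHMDS, 1.05 equiv, then TMSCl/Et3N, THF, −78 °C to reflux) should give 22 and, after the shift, 23. Aqueous work-up would hydrolyse 23 to the ring-contracted carboxylic acid F1, which is isolated. Heating F1 in DMF with pyridine should expel CO2 from this vinylogous malonic half-ester to give 24, and DBU then takes 24 to 25.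

Step 13. The tin hydroxide may discriminate poorly between the two methyl esters, cleave the isobutyrate, or promote an acyl shift to the free C9 hydroxyl. The fallback builds the acid by oxidation instead of hydrolysis. Starting from 13, alkylation of sodium trimethyl phosphonoacetate (NaH, DMF) should give the phosphonate F2. Horner–Wadsworth–Emmons reaction of F2 with aldehyde 1 (LiCl, DBU, MeCN) should give the silyl ether F3, and TBAF/AcOH the primary alcohol F4. TEMPO/PhI(OAc)2 in MeCN–water should oxidise only the primary alcohol of F4 to the carboxylic acid, which returns to the route at 16.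

Step 16. The activated glutaconic half-acid may oligomerise, react through a ketene, or acylate the C9 hydroxyl. The fallback closes the same ring at a different bond. Starting from 16, esterification with 2-methylprop-2-en-1-ol (EDC, DMAP cat., CH2Cl2) should give the methallyl ester F5. Ring-closing metathesis of F5 (Grubbs II, PhMe, 80 °C, 1 mM) would form C7=C11 within the 14-membered ring and return to the route at 20, the (E) isomer being the one needed.

Further compounds
F1 | step 18 | ring-contracted ten-membered carboxylic acid (C6–CO2H, C6 epimers) | C=C(C)[C@H]1C(C(=O)O)/C=C(/C(=O)OC)CC[C@H]2O[C@]2(COC(=O)C(C)C)[C@@H](OC(C)=O)C1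
F2 | step 13 | methyl 2-(dimethoxyphosphoryl)-4-[(2R,3R)-3-[(1S)-1-hydroxybut-3-en-1-yl]-3-(isobutyryloxymethyl)oxiran-2-yl]butanoate | COC(=O)C(CC[C@H]1O[C@]1(COC(=O)C(C)C)[C@@H](O)CC=C)P(=O)(OC)OC
F3 | step 13 | (E)-enoate from F2 and 1, carrying a CH2CH2OSi(t-Bu)Me2 group on C5 | CC(C)(C)[Si](C)(C)OCC/C=C(/C(=O)OC)CC[C@H]1O[C@]1(COC(=O)C(C)C)[C@@H](O)CC=C
F4 | step 13 | primary alcohol from F3 (C6′ as CH2OH) | OCC/C=C(/C(=O)OC)CC[C@H]1O[C@]1(COC(=O)C(C)C)[C@@H](O)CC=C
F5 | step 16 | 2-methylprop-2-en-1-yl ester of acid 16 | C=C(C)COC(=O)C/C=C(/C(=O)OC)CC[C@H]1O[C@]1(COC(=O)C(C)C)[C@@H](O)CC=C
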